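The benzene ring of the coumarin (C4a, C5, C6, C7, C8, C8a) is opened at C4a–C5. The ring carries oxygen on C6, C7, C8 and C8a, with O7 and O8a meta and C5 bare. This is the pattern left by an open chain with ketones at C8a and C7, methoxy-bearing carbons at C8 and C6 and an aldehyde carbon at C5. The key step folds such an acyclic 5,7-diketo ester, its aldehyde masked as a dimethyl acetal, into the 2,4-dimethoxyresorcinol in one operation: C4a adds to C5, methanol is lost and the ring aromatises. Lactonisation through O8a, dehydrogenation and Mitsunobu coupling of O7 with a Sharpless-derived epoxy diol complete the target.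

Key step: step 3

Remark on labels: atoms of the open chain are named by the coumarin atoms they become (future C4a, C5, C6, C7, C8, C8a).
Assumption: 1,3-dimethoxypropan-2-one is treated as a purchasable building block; it is one oxidation step away from the bulk chemical 1,3-dimethoxypropan-2-ol.

Step 1
Reactants: 1 1,3-dimethoxypropan-2-one; 2 trimethyl orthoformate
Product: 4 1,3,4,4-tetramethoxybutan-2-one (racemic), via dimethoxycarbenium tetrafluoroborate 3 (not isolated)
Conditions: 2, BF3·OEt2, CH2Cl2, −30 °C; then 1 (slight excess), i-Pr2NEt, −78 °C to rt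
Reagents that add atoms: none
Why: The dimethoxycarbenium ion made from the orthoformate and BF3 is trapped by the enol of the ketone under amine base (α-dialkoxymethylation of a ketone, a Mukaiyama-type addition), the symmetry of 1 removes any regiochemical question, and the new stereocentre is racemic and is erased in step 3.

Step 2
Reactants: 4 1,3,4,4-tetramethoxybutan-2-one; 5 methyl 5-chloro-5-oxopentanoate
Product: 6 methyl 6,8,9,9-tetramethoxy-5,7-dioxononanoate (mixture of diastereomers and enol forms)
Conditions: MgBr2·OEt2, i-Pr2NEt, CH2Cl2, 0 °C to rt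
Reagents that add atoms: none
Why: Soft enolisation with MgBr2 and a hindered amine followed by C-acylation with the acid chloride (crossed Claisen-type synthesis of a 1,3-diketone) should engage the unhindered methoxymethyl CH2 (future C8) and not the crowded methine next to the acetal (future C6), the product being held as its magnesium diketonate; the new stereocentre forms unselectively and is erased in step 3.

Step 3
Reactants: 6 methyl 6,8,9,9-tetramethoxy-5,7-dioxononanoate
Product: 9 methyl 3-(2,4-dihydroxy-3,5-dimethoxyphenyl)propanoate, via bis-silyl dienol ether 7 (not isolated), via silylated cyclohexenone 8 (not isolated)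
Conditions: TMSOTf (2.3 equiv), Et3N (2.5 equiv), CH2Cl2, 0 °C; TMSOTf (0.5 equiv), −78 to 0 °C; then HCl, MeOH, rt
Reagents that add atoms: none
Why: Proposed new method: double O-silylation converts the 2-methoxy-1,3-diketone of 6 into the 2,4-bis(silyloxy)diene 7, free TMSOTf then ionises the dimethyl acetal to an oxocarbenium ion at the future C5, and the diene terminus (future C4a) adds to it in an intramolecular Mukaiyama aldol-type step that forms the C4a–C5 bond and the carbocycle 8. The ring closes in the 6-(enolendo)-exo-trig mode, the enol double bond C4a=C8a lying inside the new ring. Methanolic HCl then removes silicon, the β-methoxy ketone loses methanol and two enolisations give the aromatic ring, so no stereocentre is created and those of 6 and 8 are erased. The closest known reactions are the Lewis-acid-mediated [3+3] cyclocondensation of 1,3-bis(silyloxy)-1,3-dienes with β-keto acetals, in which the diene terminus bonds first to the acetal carbon, and the aldol aromatisation of β-polycarbonyl chains to resorcinols. The selectivity needed is C–C over C–O closure, since an unprotected 1,3,5-tricarbonyl chain would give a 4-pyranone under Brønsted acid; both diketone oxygens are therefore silylated before the acetal is opened and the free keto aldehyde is never formed, while the central diene carbon (future C8) could only close a four-membered ring. Closure requires the isomer of 7 with C8a and C6 cis on the C7=C8 bond, which the silyl triflate is expected to supply by equilibration.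

Step 4
Reactants: 9 methyl 3-(2,4-dihydroxy-3,5-dimethoxyphenyl)propanoate
Product: 10 7-hydroxy-6,8-dimethoxy-3,4-dihydro-2H-chromen-2-one
Conditions: TsOH·H2O (cat.), toluene, reflux, removal of MeOH
Reagents that add atoms: none
Why: Acid-catalysed transesterification by the ortho hydroxyl closes the six-membered lactone (lactonisation), driven by loss of methanol, while the para hydroxyl cannot reach the ester and stays free as O7.

Step 5
Reactants: 10 7-hydroxy-6,8-dimethoxy-3,4-dihydro-2H-chromen-2-one
Product: 11 7-hydroxy-6,8-dimethoxy-2H-chromen-2-one (isofraxidin)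
Conditions: DDQ, 1,4-dioxane, reflux
Reagents that add atoms: none
Why: DDQ abstracts hydride from the benzylic C4, which is para to the free 7-hydroxyl, and loss of the C3 proton from the resulting quinone methide gives the coumarin (quinone dehydrogenation of a dihydrocoumarin).

Step 6
Reactants: 12 geranyl acetate
Product: 13 (2E)-5-(3,3-dimethyloxiran-2-yl)-3-methylpent-2-en-1-yl acetate (6,7-epoxygeranyl acetate, racemic)
Conditions: mCPBA, NaHCO3, CH2Cl2, 0 °C
Reagents that add atoms: mCPBA (3-chloroperbenzoic acid), OOC(=O)c1cccc(Cl)c1
Why: The peracid epoxidises the electron-richer 6,7-alkene in preference to the 2,3-alkene, which the allylic acetate deactivates (Prilezhaev epoxidation); the epoxide stereocentre is racemic and is destroyed in step 8.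

Step 7
Reactants: 13 6,7-epoxygeranyl acetate
Product: 14 (2E)-5-(3,3-dimethyloxiran-2-yl)-3-methylpent-2-en-1-ol (racemic)
Conditions: K2CO3 (cat.), MeOH, rt
Reagents that add atoms: none
Why: Base-catalysed transesterification with methanol (Zemplén-type methanolysis) frees the allylic alcohol without touching the epoxide.

Step 8
Reactants: 14 (2E)-5-(3,3-dimethyloxiran-2-yl)-3-methylpent-2-en-1-ol
Product: 17 (2E,5E)-3,7-dimethylocta-2,5-diene-1,7-diol, via hydroxy selenide 15 (not isolated), via selenoxide 16 (not isolated)
Conditions: PhSeSePh, NaBH4, EtOH, rt to reflux; then 30% H2O2, THF, 0 °C to rt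
Reagents that add atoms: none
Why: The selenolate opens the trisubstituted epoxide at its secondary carbon, and the derived selenoxide can only eliminate away from the fully substituted carbinol carbon, giving the E-configured tertiary allylic alcohol (epoxide opening followed by selenoxide syn-elimination).

Step 9
Reactants: 17 (2E,5E)-3,7-dimethylocta-2,5-diene-1,7-diol
Product: 18 [(2R,3R)-3-[(2E)-4-hydroxy-4-methylpent-2-en-1-yl]-3-methyloxiran-2-yl]methanol
Conditions: Ti(OiPr)4 (cat.), D-(−)-diethyl tartrate (cat.), t-BuOOH, 4 Å molecular sieves, CH2Cl2, −20 °C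
Reagents that add atoms: tert-butyl hydroperoxide, CC(C)(C)OO
Why: Sharpless asymmetric epoxidation with the D-(−)-tartrate ligand sets both stereocentres as 2R,3R by reagent control, as it does for geraniol, while the tertiary allylic alcohol with its disubstituted alkene reacts far more slowly.

Step 10
Reactants: 11 isofraxidin; 18 [(2R,3R)-3-[(2E)-4-hydroxy-4-methylpent-2-en-1-yl]-3-methyloxiran-2-yl]methanol
Product: 19 7-{[(2R,3R)-3-[(2E)-4-hydroxy-4-methylpent-2-en-1-yl]-3-methyloxiran-2-yl]methoxy}-6,8-dimethoxy-2H-chromen-2-one (CNP0325711.2)
Conditions: PPh3, DIAD, THF, 0 °C to rt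
Reagents that add atoms: none
Why: Mitsunobu etherification of the acidic phenol takes place at the primary CH2 carbon, so neither epoxide stereocentre is touched, and the tertiary alcohol is too hindered to be activated.

Compound list
1 | 1,3-dimethoxypropan-2-one | COCC(=O)COC | starting material
2 | trimethyl orthoformate | COC(OC)OC | starting material
3 | dimethoxycarbenium tetrafluoroborate | CO[CH+]OC.F[B-](F)(F)F | intermediate
4 | 1,3,4,4-tetramethoxybutan-2-one (racemic) | COCC(=O)C(OC)C(OC)OC | intermediate
5 | methyl 5-chloro-5-oxopentanoate | COC(=O)CCCC(Cl)=O | starting material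
6 | methyl 6,8,9,9-tetramethoxy-5,7-dioxononanoate (mixture of diastereomers and enol forms) | COC(=O)CCCC(=O)C(OC)C(=O)C(OC)C(OC)OC | intermediate
7 | methyl (4Z,6Z)-6,8,9,9-tetramethoxy-5,7-bis(trimethylsilyloxy)nona-4,6-dienoate (drawn as the isomer able to cyclise; racemic) | COC(=O)CC/C=C(O[Si](C)(C)C)/C(OC)=C(O[Si](C)(C)C)\C(OC)C(OC)OC | intermediate
8 | methyl 3-[3,5,6-trimethoxy-2-oxo-4-(trimethylsilyloxy)cyclohex-3-en-1-yl]propanoate (mixture of diastereomers) | COC(=O)CCC1C(OC)C(OC)C(O[Si](C)(C)C)=C(OC)C1=O | intermediate
9 | methyl 3-(2,4-dihydroxy-3,5-dimethoxyphenyl)propanoate | COC(=O)CCc1cc(OC)c(O)c(OC)c1O | intermediate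
10 | 7-hydroxy-6,8-dimethoxy-3,4-dihydro-2H-chromen-2-one | COc1cc2CCC(=O)Oc2c(OC)c1O | intermediate
11 | 7-hydroxy-6,8-dimethoxy-2H-chromen-2-one (isofraxidin) | COc1cc2ccc(=O)oc2c(OC)c1O | intermediate
12 | geranyl acetate | CC(C)=CCC/C(C)=C/COC(C)=O | starting material
13 | (2E)-5-(3,3-dimethyloxiran-2-yl)-3-methylpent-2-en-1-yl acetate (racemic) | CC(=O)OC/C=C(\C)CCC1OC1(C)C | intermediate
14 | (2E)-5-(3,3-dimethyloxiran-2-yl)-3-methylpent-2-en-1-ol (racemic) | OC/C=C(\C)CCC1OC1(C)C | intermediate
15 | (2E)-3,7-dimethyl-6-(phenylselanyl)oct-2-ene-1,7-diol (racemic) | OC/C=C(\C)CCC([Se]c1ccccc1)C(C)(C)O | intermediate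
16 | (2E)-3,7-dimethyl-6-(phenylseleninyl)oct-2-ene-1,7-diol (mixture of stereoisomers) | OC/C=C(\C)CCC([Se](=O)c1ccccc1)C(C)(C)O | intermediate
17 | (2E,5E)-3,7-dimethylocta-2,5-diene-1,7-diol | OC/C=C(\C)C/C=C/C(C)(C)O | intermediate
18 | [(2R,3R)-3-[(2E)-4-hydroxy-4-methylpent-2-en-1-yl]-3-methyloxiran-2-yl]methanol | OC[C@H]1O[C@]1(C)C/C=C/C(C)(C)O | intermediate
19 | 7-{[(2R,3R)-3-[(2E)-4-hydroxy-4-methylpent-2-en-1-yl]-3-methyloxiran-2-yl]methoxy}-6,8-dimethoxy-2H-chromen-2-one | COc1cc2ccc(=O)oc2c(OC)c1OC[C@H]1O[C@]1(C)C/C=C/C(C)(C)O | target

Total step count: 10. Longest linear sequence: 6 steps (steps 1, 2, 3, 4, 5 and 10); the side chain takes steps 6 to 9.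

Steps most likely to fail

1. Step 3 (new method). Closure may take place through oxygen and not carbon, the oxygen at the future C8a adding to the acetal carbon and leading on to a 4-pyranone. The second silylation may also go toward the methine next to the acetal, with loss of methoxide, or the enol ether geometry may fail to equilibrate so that the chain cannot fold. The fallback uses known chemistry, sets out from 6 and returns at 10. Dilute HCl in THF would turn 6 into the pyranone methyl 4-(3,5-dimethoxy-4-oxo-4H-pyran-2-yl)butanoate F1, the usual acid cyclodehydration of a 1,3,5-tricarbonyl chain. Hot aqueous KOH would then open the pyranone at its unsubstituted ring carbon and the open tricarbonyl anion would close by the base-induced aldol aromatisation known from the conversion of 2,6-dimethyl-4-pyranone into orcinol. The ester is saponified on the way, and acidification would give 3-(2,4-dihydroxy-3,5-dimethoxyphenyl)propanoic acid F2. Heating F2 with TsOH in toluene would close the lactone 10. This path forms the same C4a–C5 bond but is expected to be less efficient.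

2. Step 2. Enolisation may occur toward the methine next to the acetal and be followed by β-elimination of methoxide, or the enolate may be acylated on oxygen. The fallback sets out from 4 and returns at 6. The kinetic enolate of 4, made with LiN(iPr)2 in THF at −78 °C, would add to commercial methyl 5-oxopentanoate in an aldol reaction to give methyl 5-hydroxy-6,8,9,9-tetramethoxy-7-oxononanoate F3. Oxidation of F3 with Dess–Martin periodinane would give the diketone 6.

3. Step 5. The quinone may over-oxidise the electron-rich free phenol (oxidative coupling) in competition with hydride abstraction at C4. The fallback sets out from 10 and returns at 11.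
- Silylation with TBSCl and imidazole would give 7-[(tert-butyldimethylsilyl)oxy]-6,8-dimethoxy-3,4-dihydro-2H-chromen-2-one F4.
- Enolisation with LiN(SiMe3)2 at −78 °C and trapping with PhSeBr would give the 3-phenylselanyl lactone F5.
- H2O2 would oxidise it to the selenoxide F6, which eliminates in the syn sense to 7-[(tert-butyldimethylsilyl)oxy]-6,8-dimethoxy-2H-chromen-2-one F7.
- Bu4NF buffered with acetic acid would then free the phenol 11.

Further compounds
F1 | step 3 | methyl 4-(3,5-dimethoxy-4-oxo-4H-pyran-2-yl)butanoate | COC(=O)CCCc1occ(OC)c(=O)c1OC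
F2 | step 3 | 3-(2,4-dihydroxy-3,5-dimethoxyphenyl)propanoic acid | OC(=O)CCc1cc(OC)c(O)c(OC)c1O
F3 | step 2 | methyl 5-hydroxy-6,8,9,9-tetramethoxy-7-oxononanoate (mixture of diastereomers) | COC(=O)CCCC(O)C(OC)C(=O)C(OC)C(OC)OC
F4 | step 5 | 7-[(tert-butyldimethylsilyl)oxy]-6,8-dimethoxy-3,4-dihydro-2H-chromen-2-one | COc1cc2CCC(=O)Oc2c(OC)c1O[Si](C)(C)C(C)(C)C
F5 | step 5 | 7-[(tert-butyldimethylsilyl)oxy]-6,8-dimethoxy-3-(phenylselanyl)-3,4-dihydro-2H-chromen-2-one (racemic) | COc1cc2CC([Se]c3ccccc3)C(=O)Oc2c(OC)c1O[Si](C)(C)C(C)(C)C
F6 | step 5 | 7-[(tert-butyldimethylsilyl)oxy]-6,8-dimethoxy-3-(phenylseleninyl)-3,4-dihydro-2H-chromen-2-one (mixture of stereoisomers) | COc1cc2CC([Se](=O)c3ccccc3)C(=O)Oc2c(OC)c1O[Si](C)(C)C(C)(C)C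
F7 | step 5 | 7-[(tert-butyldimethylsilyl)oxy]-6,8-dimethoxy-2H-chromen-2-one | COc1cc2ccc(=O)oc2c(OC)c1O[Si](C)(C)C(C)(C)C
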